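**Retrosynthetic overview**
1. Target ⇒ its C1 silyl ether ⇒ ring C of the naphthalene opened across C3′–C4′ and C1′–C2′, giving a 5-methoxybenzocyclobutenone that carries the tetralin on its sp3 carbon, plus (Z)-2-ethoxyvinyllithium (4π opening, 6π closing, loss of EtOH).
2. Feature used: in the naphthalene, ring C bears C4′–OH para to C1′ (bonded to tetralin C4) and peri to C5′–OMe of ring D; this is a benzocyclobutenone with C=O next to the OMe-bearing arene carbon, enlarged by C2′/C3′.
3. Benzocyclobutenone ⇒ [2+2] of 3-methoxybenzyne (from 2-iodo-3-methoxyphenyl triflate, made from 3-methoxyphenol) with the ketene silyl acetal of the cis-tetralinylacetate; aryne polarisation puts the ketal carbon ortho to OMe.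
4. Tetralinylacetate ⇒ 5-methoxy-1-tetralone: CBS reduction (C1), silylation, benzylic oxidation at C4, Horner–Wadsworth–Emmons olefination, hydrogenation anti to the silyloxy group (C4, cis).
5. Ring order: rings A/B (tetralone) and ring D (phenol) are bought; the four-membered ring is formed next and ring C last.

Key step: step 12

Assumption: the four starting materials (1, 6, 11, 21) are commercial. Locants C1–C8a (tetralin, rings A/B) and C1′–C8a′ (naphthalene, rings C/D) follow the target; in intermediates named as tetralin-1-yl groups the attachment carbon is C1, the silyloxy carbon C4 and the methoxy carbon C8.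

**Step 1**
Reactants: 1 5-methoxy-1-tetralone
Product: 2 (1S)-5-methoxy-1,2,3,4-tetrahydronaphthalen-1-ol
Conditions: (R)-Me-CBS oxazaborolidine (cat.), BH3·SMe2, THF, −20 → 0 °C; then MeOH
Reagents that add atoms: none
Why: Corey–Bakshi–Shibata reduction of an aryl alkyl ketone, in which the (R)-catalyst, with the arene as the large group, should deliver hydride so as to give the (S)-carbinol.

**Step 2**
Reactants: 2 (1S)-5-methoxy-1,2,3,4-tetrahydronaphthalen-1-ol
Product: 3 tert-butyl{[(1S)-5-methoxy-1,2,3,4-tetrahydronaphthalen-1-yl]oxy}dimethylsilane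
Conditions: t-BuMe2SiCl, imidazole, DMF, rt
Reagents that add atoms: tert-butyldimethylsilyl chloride, CC(C)(C)[Si](C)(C)Cl
Why: Imidazole-promoted O-silylation of a secondary alcohol, which does not touch the stereocentre and gives an ether stable to the bases and organolithiums used later.

**Step 3**
Reactants: 3 tert-butyl{[(1S)-5-methoxy-1,2,3,4-tetrahydronaphthalen-1-yl]oxy}dimethylsilane
Product: 5 (4S)-4-(tert-butyldimethylsilyloxy)-8-methoxy-3,4-dihydronaphthalen-1(2H)-one, via benzylic alcohol 4 (not isolated)
Conditions: DDQ, 1,4-dioxane–H2O, rt → 50 °C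
Reagents that add atoms: water, O
Why: DDQ benzylic oxidation, in which hydride abstraction should occur at C4 because only that cation is conjugated with the ortho methoxy group (C1–H is meta to OMe, tertiary and shielded by the silyl group); water traps the cation and alcohol 4 is oxidised on to the aryl ketone, the C1 stereocentre staying untouched.

**Step 4**
Reactants: 5 (4S)-4-(tert-butyldimethylsilyloxy)-8-methoxy-3,4-dihydronaphthalen-1(2H)-one; 6 triethyl phosphonoacetate
Product: 7 ethyl (2E)-2-[(4S)-4-(tert-butyldimethylsilyloxy)-8-methoxy-3,4-dihydronaphthalen-1(2H)-ylidene]acetate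
Conditions: NaH, THF, 0 °C → reflux
Reagents that add atoms: none
Why: Horner–Wadsworth–Emmons olefination of the tetralone carbonyl, expected to favour the (E)-enoate; any endocyclic double-bond isomer formed alongside converges in step 5.

**Step 5**
Reactants: 7 ethyl (2E)-2-[(4S)-4-(tert-butyldimethylsilyloxy)-8-methoxy-3,4-dihydronaphthalen-1(2H)-ylidene]acetate
Product: 8 ethyl 2-[(1S,4S)-4-(tert-butyldimethylsilyloxy)-8-methoxy-1,2,3,4-tetrahydronaphthalen-1-yl]acetate
Conditions: H2 (1 atm), 10% Pd/C, EtOAc, rt
Reagents that add atoms: none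
Why: Heterogeneous catalytic hydrogenation, in which the tetralin should adsorb on the face opposite to the pseudoaxial silyloxy group, so that hydrogen adds anti to OSi and the new stereocentre (S) comes out cis to C4–O, the usual outcome for 1,4-disubstituted tetralins made this way; any trans isomer should be removable by chromatography.

**Step 6**
Reactants: 8 ethyl 2-[(1S,4S)-4-(tert-butyldimethylsilyloxy)-8-methoxy-1,2,3,4-tetrahydronaphthalen-1-yl]acetate
Product: 10 {[(1E)-1-ethoxy-2-[(1S,4S)-4-(tert-butyldimethylsilyloxy)-8-methoxy-1,2,3,4-tetrahydronaphthalen-1-yl]ethenyl]oxy}trimethylsilane, via lithium enolate 9 (not isolated)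
Conditions: LiN(i-Pr)2, THF, −78 °C; then Me3SiCl, −78 °C → rt; non-aqueous work-up (pentane, filtration)
Reagents that add atoms: chlorotrimethylsilane, C[Si](C)(C)Cl
Why: Kinetic ester enolisation followed by O-silylation gives the ketene silyl acetal (its geometry is of no consequence), and neither the silyl ether nor the two benzylic stereocentres, which are not acidic under these conditions, is affected.

**Step 7**
Reactants: 11 3-methoxyphenol
Product: 12 1-methoxy-3-(methoxymethoxy)benzene
Conditions: MeOCH2Cl, i-Pr2NEt, CH2Cl2, 0 °C → rt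
Reagents that add atoms: chloromethyl methyl ether, COCCl
Why: O-alkylation of the phenol (methoxymethyl ether formation) installs a second, strong ortho-directing group.

**Step 8**
Reactants: 12 1-methoxy-3-(methoxymethoxy)benzene
Product: 14 2-iodo-1-methoxy-3-(methoxymethoxy)benzene, via aryllithium 13 (not isolated)
Conditions: n-BuLi, THF, 0 °C → rt; then I2, −78 °C → rt
Reagents that add atoms: iodine, II
Why: Directed ortho-metalation takes place at C2, the position flanked by both oxygen directing groups, and the aryllithium is quenched by iodine.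

**Step 9**
Reactants: 14 2-iodo-1-methoxy-3-(methoxymethoxy)benzene
Product: 15 2-iodo-3-methoxyphenol
Conditions: HCl (cat.), MeOH, 50 °C
Reagents that add atoms: none
Why: Acid-catalysed transacetalisation removes the methoxymethyl group as dimethoxymethane while the aryl iodide and the methyl ether are inert.

**Step 10**
Reactants: 15 2-iodo-3-methoxyphenol
Product: 16 2-iodo-3-methoxyphenyl trifluoromethanesulfonate
Conditions: Tf2O, pyridine, CH2Cl2, 0 °C
Reagents that add atoms: trifluoromethanesulfonic anhydride, O=S(=O)(OS(=O)(=O)C(F)(F)F)C(F)(F)F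
Why: O-sulfonylation of the phenol gives the ortho-iodoaryl triflate, a precursor that releases the aryne at −78 °C on iodine–lithium exchange.

**Step 11**
Reactants: 10 ketene silyl acetal (from step 6); 16 2-iodo-3-methoxyphenyl trifluoromethanesulfonate (excess)
Product: 20 (8RS)-8-[(1S,4S)-4-(tert-butyldimethylsilyloxy)-8-methoxy-1,2,3,4-tetrahydronaphthalen-1-yl]-5-methoxybicyclo[4.2.0]octa-1,3,5-trien-7-one, via 2-lithio-3-methoxyphenyl triflate 17 (not isolated), via 3-methoxybenzyne 18 (not isolated), via silyl ketal cycloadduct 19 (not isolated)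
Conditions: n-BuLi (slow addition), THF, −78 °C; then 0.5 M HCl, THF, 0 °C
Reagents that add atoms: none
Why: Aryne–ketene silyl acetal [2+2] cycloaddition, in which iodine–lithium exchange gives 17 and loss of LiOTf gives aryne 18; the nucleophilic carbon of 10 attacks the aryne carbon meta to OMe and the aryl anion ortho to OMe closes on the oxocarbenium carbon, so the ketal carbon of 19 and hence the carbonyl of 20 lies next to the OMe-bearing carbon, and mild acid cleaves the trimethylsilyl ketal without touching the silyl ether (unreacted 10 returns ester 8 on work-up).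

**Step 12**
Reactants: 20 benzocyclobutenone (from step 11); 21 (Z)-1-bromo-2-ethoxyethene
Product: 26 4-[(1S,4S)-4-(tert-butyldimethylsilyloxy)-8-methoxy-1,2,3,4-tetrahydronaphthalen-1-yl]-8-methoxynaphthalen-1-ol, via (Z)-2-ethoxyvinyllithium 22 (not isolated), via lithium benzocyclobutenoxide 23 (not isolated), via o-quinodimethane dienolate 24 (not isolated), via lithium 3-ethoxydihydronaphthalenolate 25 (not isolated)
Conditions: 21, t-BuLi (2 equiv per 21), THF–Et2O, −78 °C; then 20, −78 °C → rt; aq NH4Cl
Reagents that add atoms: none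
Why: Alkenyllithium 22 adds to the strained carbonyl of 20, which cannot enolise without forming a benzocyclobutadiene, from the face away from the tetralinyl group and gives alkoxide 23. On warming, the oxyanion accelerates conrotatory 4π opening of the C7–C8 bond to the o-quinodimethane dienolate 24, and disrotatory 6π electrocyclisation of its triene C2′=C3′–C4′=C4a′–C8a′=C1′ joins C1′ to C2′ and closes ring C as enolate 25 (the C3′–C4′ bond stems from the addition); E1cB loss of ethoxide and tautomerisation then give the naphtholate. The closest known reaction type is the ring expansion of benzocyclobutenones to 1-naphthols by addition of alkenyllithiums, 2-alkoxyvinyllithiums included. No stereocentre is formed, since C1′ becomes an arene carbon, so both C8 epimers of 20 converge and the tetralin centres C1 and C4 are only spectators. The step needs opening of the C(O)–C(sp3) bond with the vinyl group turned inward, which the strong outward preference of the oxido substituent secures, and a defined naphthol regiochemistry, which is fixed beforehand because the carbonyl of 20 sits next to the OMe-bearing carbon (OH ends peri to OMe and para to the tetralin). The Z-ethoxy group serves only as the leaving group that brings ring C to the aromatic oxidation level.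

**Step 13**
Reactants: 26 4-[(1S,4S)-4-(tert-butyldimethylsilyloxy)-8-methoxy-1,2,3,4-tetrahydronaphthalen-1-yl]-8-methoxynaphthalen-1-ol
Product: 27 (1S,4S)-4-(4-hydroxy-5-methoxynaphthalen-1-yl)-5-methoxy-1,2,3,4-tetrahydronaphthalen-1-ol
Conditions: Bu4NF, AcOH, THF, 0 °C → rt
Reagents that add atoms: none
Why: Fluoride-mediated desilylation, buffered with acetic acid so that the electron-rich naphthol is not exposed to strong base, frees the C1 alcohol without touching either stereocentre.

**Compound list**
1 | 5-methoxy-1-tetralone | COc1cccc2c1CCCC2=O | starting material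
2 | (1S)-5-methoxy-1,2,3,4-tetrahydronaphthalen-1-ol | COc1cccc2c1CCC[C@@H]2O | intermediate
3 | tert-butyl{[(1S)-5-methoxy-1,2,3,4-tetrahydronaphthalen-1-yl]oxy}dimethylsilane | COc1cccc2c1CCC[C@@H]2O[Si](C)(C)C(C)(C)C | intermediate
4 | (4S)-4-(tert-butyldimethylsilyloxy)-8-methoxy-1,2,3,4-tetrahydronaphthalen-1-ol, both C1 epimers (not isolated) | COc1cccc2c1C(O)CC[C@@H]2O[Si](C)(C)C(C)(C)C | intermediate
5 | (4S)-4-(tert-butyldimethylsilyloxy)-8-methoxy-3,4-dihydronaphthalen-1(2H)-one | COc1cccc2c1C(=O)CC[C@@H]2O[Si](C)(C)C(C)(C)C | intermediate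
6 | triethyl phosphonoacetate | CCOC(=O)CP(=O)(OCC)OCC | starting material
7 | ethyl (2E)-2-[(4S)-4-(tert-butyldimethylsilyloxy)-8-methoxy-3,4-dihydronaphthalen-1(2H)-ylidene]acetate | CCOC(=O)/C=C1\CC[C@H](O[Si](C)(C)C(C)(C)C)c2cccc(OC)c12 | intermediate
8 | ethyl 2-[(1S,4S)-4-(tert-butyldimethylsilyloxy)-8-methoxy-1,2,3,4-tetrahydronaphthalen-1-yl]acetate (cis) | CCOC(=O)C[C@@H]1CC[C@H](O[Si](C)(C)C(C)(C)C)c2cccc(OC)c12 | intermediate
9 | lithium enolate of 8, OLi trans to the tetralinyl group (not isolated) | CCO/C(O[Li])=C\[C@@H]1CC[C@H](O[Si](C)(C)C(C)(C)C)c2cccc(OC)c12 | intermediate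
10 | {[(1E)-1-ethoxy-2-[(1S,4S)-4-(tert-butyldimethylsilyloxy)-8-methoxy-1,2,3,4-tetrahydronaphthalen-1-yl]ethenyl]oxy}trimethylsilane | CCO/C(O[Si](C)(C)C)=C\[C@@H]1CC[C@H](O[Si](C)(C)C(C)(C)C)c2cccc(OC)c12 | intermediate
11 | 3-methoxyphenol | COc1cccc(O)c1 | starting material
12 | 1-methoxy-3-(methoxymethoxy)benzene | COCOc1cccc(OC)c1 | intermediate
13 | [2-methoxy-6-(methoxymethoxy)phenyl]lithium (not isolated) | COCOc1cccc(OC)c1[Li] | intermediate
14 | 2-iodo-1-methoxy-3-(methoxymethoxy)benzene | COCOc1cccc(OC)c1I | intermediate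
15 | 2-iodo-3-methoxyphenol | COc1cccc(O)c1I | intermediate
16 | 2-iodo-3-methoxyphenyl trifluoromethanesulfonate | COc1cccc(OS(=O)(=O)C(F)(F)F)c1I | intermediate
17 | 2-lithio-3-methoxyphenyl trifluoromethanesulfonate (not isolated) | COc1cccc(OS(=O)(=O)C(F)(F)F)c1[Li] | intermediate
18 | 3-methoxybenzyne, 1-methoxy-2,3-didehydrobenzene (not isolated) | COC1=CC=CC#C1 | intermediate
19 | 7-ethoxy-5-methoxy-8-[(1S,4S)-4-(tert-butyldimethylsilyloxy)-8-methoxy-1,2,3,4-tetrahydronaphthalen-1-yl]-7-(trimethylsilyloxy)bicyclo[4.2.0]octa-1,3,5-triene (not isolated) | COc1cccc2c1C(OCC)(O[Si](C)(C)C)C2[C@@H]3CC[C@H](O[Si](C)(C)C(C)(C)C)c4cccc(OC)c43 | intermediate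
20 | (8RS)-8-[(1S,4S)-4-(tert-butyldimethylsilyloxy)-8-methoxy-1,2,3,4-tetrahydronaphthalen-1-yl]-5-methoxybicyclo[4.2.0]octa-1,3,5-trien-7-one | COc1cccc2c1C(=O)C2[C@@H]3CC[C@H](O[Si](C)(C)C(C)(C)C)c4cccc(OC)c43 | intermediate
21 | (Z)-1-bromo-2-ethoxyethene | CCO/C=C\Br | starting material
22 | (Z)-2-ethoxyvinyllithium (not isolated) | CCO/C=C\[Li] | intermediate
23 | lithium 7-[(Z)-2-ethoxyethenyl]-5-methoxy-8-[(1S,4S)-4-(tert-butyldimethylsilyloxy)-8-methoxy-1,2,3,4-tetrahydronaphthalen-1-yl]bicyclo[4.2.0]octa-1,3,5-trien-7-olate (not isolated) | COc1cccc2c1C(O[Li])(/C=C\OCC)C2[C@@H]3CC[C@H](O[Si](C)(C)C(C)(C)C)c4cccc(OC)c43 | intermediate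
24 | o-quinodimethane dienolate: lithium 3-ethoxy-1-{2-methoxy-6-[(tetralin-1-yl)methylidene]cyclohexa-2,4-dien-1-ylidene}prop-2-en-1-olate, oxido outward and (Z)-ethoxyvinyl inward (not isolated) | [Li]O/C(/C=C\OCC)=C1/C(=C[C@@H]2CC[C@H](O[Si](C)(C)C(C)(C)C)c3cccc(OC)c32)C=CC=C1OC | intermediate
25 | lithium 3-ethoxy-8-methoxy-4-[(1S,4S)-4-(tert-butyldimethylsilyloxy)-8-methoxy-1,2,3,4-tetrahydronaphthalen-1-yl]-3,4-dihydronaphthalen-1-olate (not isolated) | [Li]OC1=CC(OCC)C([C@@H]3CC[C@H](O[Si](C)(C)C(C)(C)C)c4cccc(OC)c43)c2cccc(OC)c12 | intermediate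
26 | 4-[(1S,4S)-4-(tert-butyldimethylsilyloxy)-8-methoxy-1,2,3,4-tetrahydronaphthalen-1-yl]-8-methoxynaphthalen-1-ol | COc1cccc2c1[C@H](c1ccc(O)c3c(OC)cccc13)CC[C@@H]2O[Si](C)(C)C(C)(C)C | intermediate
27 | (1S,4S)-4-(4-hydroxy-5-methoxynaphthalen-1-yl)-5-methoxy-1,2,3,4-tetrahydronaphthalen-1-ol | COc1cccc2c1[C@H](c1ccc(O)c3c(OC)cccc13)CC[C@@H]2O | target

**Step count**
Total: 13 steps. Longest linear sequence: 9 steps (steps 1–6, 11, 12, 13); steps 7–10 form the side branch to the aryne precursor.

**Steps most likely to fail**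

Step 12 (key step). The Z-ethoxy group and the tetralinyl group both end up on the inside of the closing triene. The 6π closure may then be slow enough that a [1,5]-hydrogen shift from the tetralinyl C–H in the o-quinodimethane (which would also erase the C4 stereocentre) competes, or that the alkoxide cleaves at the aryl–C(O) bond instead. The fallback sets out from 20 and uses unsubstituted vinyllithium (from tetravinylstannane and n-BuLi, THF, −78 °C → rt), which has no inside substituent on the closing terminus. The same opening and closure should end, after protonation, at 4-[(1S,4S)-4-(tert-butyldimethylsilyloxy)-8-methoxy-1,2,3,4-tetrahydronaphthalen-1-yl]-8-methoxy-3,4-dihydronaphthalen-1(2H)-one F4. Aromatisation then becomes a separate oxidation: LiN(SiMe3)2 and Me3SiCl give the trimethylsilyl enol ether of F4, [3,4-dihydronaphthalen-1-yl]oxytrimethylsilane F5, and Saegusa–Ito dehydrogenation with Pd(OAc)2 in MeCN gives the naphthalen-1(4H)-one F6. F6 tautomerises to the naphthol, and the route is rejoined at 26.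

Step 3. Hydride abstraction could occur at C1–H instead, with loss of the silyl ether and return to ketone 1, or the C4 cation could eliminate and aromatise to a naphthalene before water captures it. The fallback sets out from 2 and changes the protecting group to one that deactivates C1–H inductively, with a chromium oxidant. Acetylation (Ac2O, pyridine) gives (1S)-5-methoxy-1,2,3,4-tetrahydronaphthalen-1-yl acetate F1. CrO3 in AcOH–H2O oxidises the only benzylic methylene to (1S)-5-methoxy-4-oxo-1,2,3,4-tetrahydronaphthalen-1-yl acetate F2. K2CO3 in MeOH at 0 °C frees (4S)-4-hydroxy-8-methoxy-3,4-dihydronaphthalen-1(2H)-one F3, and t-BuMe2SiCl/imidazole returns to the route at 5.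

Step 5. Facial discrimination across the 1,4-relationship could be poor (giving trans ester), and hydrogenolysis of the benzylic C–O bond on palladium is possible. The fallback sets out from geometrically pure (E)-7 and replaces substrate-controlled surface hydrogenation by ligand-controlled conjugate reduction with a copper hydride: Cu(OAc)2, the enantiomer of p-tol-BINAP that delivers hydride anti to OSi, polymethylhydrosiloxane, t-BuOH, toluene. This leaves the benzylic ether untouched and comes back to the route at 8; it makes no new compound (F0).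

**Further compounds**
F1 | step 3 | (1S)-5-methoxy-1,2,3,4-tetrahydronaphthalen-1-yl acetate | COc1cccc2c1CCC[C@@H]2OC(C)=O
F2 | step 3 | (1S)-5-methoxy-4-oxo-1,2,3,4-tetrahydronaphthalen-1-yl acetate | COc1cccc2c1C(=O)CC[C@@H]2OC(C)=O
F3 | step 3 | (4S)-4-hydroxy-8-methoxy-3,4-dihydronaphthalen-1(2H)-one | COc1cccc2c1C(=O)CC[C@@H]2O
F0 | step 5 | none | none
F4 | step 12 | 4-[(1S,4S)-4-(tert-butyldimethylsilyloxy)-8-methoxy-1,2,3,4-tetrahydronaphthalen-1-yl]-8-methoxy-3,4-dihydronaphthalen-1(2H)-one (both C4 epimers) | COc1cccc2c1C(=O)CCC2[C@@H]3CC[C@H](O[Si](C)(C)C(C)(C)C)c4cccc(OC)c43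
F5 | step 12 | {[4-[(1S,4S)-4-(tert-butyldimethylsilyloxy)-8-methoxy-1,2,3,4-tetrahydronaphthalen-1-yl]-8-methoxy-3,4-dihydronaphthalen-1-yl]oxy}trimethylsilane | COc1cccc2c1C(O[Si](C)(C)C)=CCC2[C@@H]3CC[C@H](O[Si](C)(C)C(C)(C)C)c4cccc(OC)c43
F6 | step 12 | 4-[(1S,4S)-4-(tert-butyldimethylsilyloxy)-8-methoxy-1,2,3,4-tetrahydronaphthalen-1-yl]-8-methoxynaphthalen-1(4H)-one | COc1cccc2c1C(=O)C=CC2[C@@H]3CC[C@H](O[Si](C)(C)C(C)(C)C)c4cccc(OC)c43
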